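**Retrosynthetic overview**

1. The target is 1β-O-(E)-p-coumaroyl-5α-hydroxypolygodial (drimane numbering: ring A = C1–C5, C10; ring B = C5–C10; C11 on C9, C12 on C8). End game: phenol desilylation ⇐ Swern oxidation of the 11,12-diol ⇐ acylation of C1–OH.
2. The diol comes from hydride opening of a tricyclic γ-menthyloxy butenolide (temporary ring C8–C9–C11–O–C12) that carries C11/C12 and relays stereochemistry.
3. Ring B is made last, in one flask: C7=C8 by Horner–Wadsworth–Emmons olefination of a C8 phosphonate with acetaldehyde (C6–C7), then C5–C6 by intramolecular vinylogous aldol addition of the resulting dienolate to the C5 ketone.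
4. Enabling feature: in ring B the array C5(OH)–C6H2–C7H=C8–C12=O is a δ-hydroxy enoate, and C5 lies between the quaternary C4 and C10, so the precursor ketone cannot enolise and can only act as the electrophile.
5. Precursor: ring A enone 1 → conjugate silylation (sets C1) → enolate Michael addition to (5R)-menthyloxybutenolide 3 (sets C10, C9) → Si to O, pivalate, phosphonate. Ring order: A (bought), butenolide (bought, temporary), B (step 6).

Key step: step 6

Remark: compound 1 is taken as a catalogue compound, and the sense of induction in step 1 is assumed to follow the analogous rhodium/BINAP aryl transfers (the antipodal ligand is used if it proves opposite).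

Step 1
Reactants: 1 2,6,6-trimethylcyclohex-2-en-1-one
Product: 2 (3R)-3-[dimethyl(phenyl)silyl]-2,6,6-trimethylcyclohexan-1-one (C2 epimers)
Conditions: PhMe2Si–B(pin) (1.3 equiv), [Rh(cod)2]OTf (5 mol %), (R)-BINAP (6 mol %), Et3N, 1,4-dioxane/H2O 10:1, 45 °C
Reagents that add atoms: (dimethylphenylsilyl)boronic acid pinacol ester, C[Si](C)(c1ccccc1)B1OC(C)(C)C(C)(C)O1
Why: Rhodium-catalysed enantioselective conjugate silyl transfer to a cyclic enone, in which the BINAP-bound silylrhodium adds to one face of the unhindered β-carbon and so sets the silicon-bearing centre (the later C1), while the adjacent methyl-bearing centre is inconsequential because it is enolised in step 2.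

Step 2
Reactants: 2 (3R)-silyl ketone; 3 (5R)-5-(l-menthyloxy)furan-2(5H)-one
Product: 4 Michael adduct (4S,5R)-4-{(1R,6R)-6-[dimethyl(phenyl)silyl]-1,3,3-trimethyl-2-oxocyclohexyl}-5-(l-menthyloxy)oxolan-2-one
Conditions: LiN(iPr)2 (1.05 equiv), THF, −78 °C; then 3 (1.1 equiv), −78 °C; AcOH quench at −78 °C
Reagents that add atoms: none
Why: Michael addition of the only possible lithium enolate of 2 to the γ-alkoxybutenolide, in which the enolate reacts anti to the bulky pseudoaxial silyl group on the neighbouring carbon (setting the C10 quaternary centre with methyl cis to silicon) and the butenolide reacts anti to its menthyloxy group (setting C9), so that each new centre is fixed by its nearest existing stereocentre.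

Step 3
Reactants: 4 Michael adduct
Product: 5 (4S,5R)-4-[(1S,6R)-6-hydroxy-1,3,3-trimethyl-2-oxocyclohexyl]-5-(l-menthyloxy)oxolan-2-one
Conditions: KBr, AcOOH, NaOAc, AcOH, 0 °C → rt
Reagents that add atoms: peracetic acid, CC(=O)OO
Why: Fleming–Tamao oxidation (bromodesilylation of the phenyl group, then peracid-induced migration from silicon to oxygen) should convert C1–Si into C1–OH with retention, the ketone between two quaternary carbons being too hindered for Baeyer–Villiger oxidation under the buffered conditions.

Step 4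
Reactants: 5 hydroxy ketone
Product: 6 (1R,2S)-2-[(2R,3S)-2-(l-menthyloxy)-5-oxooxolan-3-yl]-2,4,4-trimethyl-3-oxocyclohexyl 2,2-dimethylpropanoate
Conditions: t-BuCOCl (3 equiv), DMAP (0.3 equiv), pyridine, 50 °C
Reagents that add atoms: pivaloyl chloride, CC(C)(C)C(=O)Cl
Why: DMAP-catalysed acylation gives a non-enolisable pivalate that blocks retro-aldol cleavage of the C1–C10 bond in the basic steps 5 and 6, keeps the C1 substituent small and oxygen-linked for step 6, and is removed by the hydride of step 7 without an extra operation.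

Step 5
Reactants: 6 pivalate
Product: 8 α-phosphono lactone (C8 diethoxyphosphoryl derivative of 6; C8 epimers), via enol phosphate 7 (not isolated)
Conditions: LiN(iPr)2 (1.1 equiv), THF, −78 °C; ClP(O)(OEt)2, −78 → 0 °C; LiN(iPr)2 (2.2 equiv), −78 → −20 °C; AcOH
Reagents that add atoms: diethyl chlorophosphate, CCOP(=O)(Cl)OCC
Why: O-phosphorylation of the lactone enolate followed by base-induced 1,3-migration of phosphorus from oxygen to carbon (vinyl phosphate to α-phosphono lactone rearrangement) should place the phosphonate at C8, the only enolisable position because the ketone has no α-hydrogen, and the C8 configuration is irrelevant.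

Step 6
Reactants: 8 α-phosphono lactone; 9 acetaldehyde
Product: 11 5α-hydroxy-11-(l-menthyloxy)-1β-(pivaloyloxy)drim-7-en-12,11-olide, via α-ethylidene lactone 10 (not isolated)
Conditions: NaN(SiMe3)2 (1.05 equiv), THF, −78 °C; 9 (1.2 equiv), −78 → 0 °C; then LiN(SiMe3)2 (1.6 equiv), −78 → −30 °C; AcOH quench at −78 °C
Reagents that add atoms: none
Why: Proposed new method: acetaldehyde acts as a two-carbon linchpin whose carbonyl carbon (C7) is first joined to C8 by Horner–Wadsworth–Emmons olefination of the phosphonate anion and whose methyl carbon (C6), now the γ-position of an α-alkylidene lactone, is then deprotonated to a dienolate that adds to the C5 ketone in an intramolecular vinylogous aldol reaction, so that C7=C8 and C5–C6 form in one flask; the closest known reaction types are the olefination of α-phosphono lactones with aldehydes and the γ-selective intramolecular aldol cyclisation of ester dienolates onto ketones. Ring B closes in the 6-(enolendo)-exo-trig mode, attack through C8 being excluded because it would give a cyclobutanol. The new C5 carbinol centre is controlled by C9 and C10: the planar butenolide dienolate fused at C8–C9 holds C11 pseudo-equatorial and H9 pseudo-axial, which places the C10 methyl axial on the forming ring B, and ring A then closes as the chair with the C1 pivalate equatorial, giving the trans-decalin with the 5α-oxygen anti to the methyl. Cis closure would need the other ring A chair, with C9 syn-axial to a C4 methyl and the C1 oxygen syn-axial to the C5 oxygen. Chemoselectivity rests on the C5 ketone being non-enolisable and on the C6 methyl being the most acidic remaining site, and the E/Z ratio of 10 is irrelevant because the dienolate erases it. The lithium aldolate is quenched cold so that the hindered tertiary alkoxide does not reopen by retro-aldol cleavage.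

Step 7
Reactants: 11 tricyclic hydroxy lactone
Product: 12 drim-7-ene-1β,5α,11,12-tetraol
Conditions: LiAlH4 (6 equiv), THF, −20 °C → rt; H2O/aq NaOH work-up
Reagents that add atoms: none
Why: Hydride reduction of the γ-alkoxy butenolide (an acylal) should open it through the C12 enal and the C11 aldehyde, both reduced at once to the 11,12-diol with loss of menthol and without epimerising C9, with 1,2-reduction at the conjugated carbonyl and cleavage of the pivalate in the same operation.

Step 8
Reactants: 12 tetraol
Product: 13 11,12-bis[(tert-butyldimethylsilyl)oxy]drim-7-ene-1β,5α-diol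
Conditions: TBSCl (2.2 equiv), imidazole, DMF, 0 °C
Reagents that add atoms: tert-butyldimethylsilyl chloride, CC(C)(C)[Si](C)(C)Cl
Why: Sterically controlled silylation of the two primary alcohols (C11, C12) over the neopentyl secondary C1–OH and the tertiary C5–OH should leave C1–OH as the only acylable hydroxyl.

Step 9
Reactants: 14 (E)-p-coumaric acid
Product: 16 (E)-3-{4-[(tert-butyldimethylsilyl)oxy]phenyl}prop-2-enoic acid, via bis-silyl derivative 15 (not isolated)
Conditions: TBSCl (2.5 equiv), imidazole, DMF, rt; then AcOH/THF/H2O, rt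
Reagents that add atoms: tert-butyldimethylsilyl chloride, CC(C)(C)[Si](C)(C)Cl
Why: Exhaustive silylation followed by selective hydrolysis of the labile silyl ester should give the phenol-protected acid, the aryl silyl ether being stable to aqueous acetic acid.

Step 10
Reactants: 13 bis-silyl diol; 16 silyl-protected coumaric acid
Product: 18 11,12-bis[(tert-butyldimethylsilyl)oxy]-5α-hydroxydrim-7-en-1β-yl (E)-3-{4-[(tert-butyldimethylsilyl)oxy]phenyl}prop-2-enoate, via mixed anhydride 17 (not isolated)
Conditions: 16, 2,4,6-trichlorobenzoyl chloride, Et3N, THF, rt; then 13, DMAP, toluene, rt → 60 °C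
Reagents that add atoms: none
Why: Yamaguchi esterification should acylate the hindered secondary C1–OH through the acylpyridinium derived from the mixed anhydride while the tertiary C5–OH stays untouched, and the E geometry of the cinnamate is carried through unchanged.

Step 11
Reactants: 18 tris-silyl ester
Product: 19 5α,11,12-trihydroxydrim-7-en-1β-yl (E)-3-{4-[(tert-butyldimethylsilyl)oxy]phenyl}prop-2-enoate
Conditions: CSA (0.1 equiv), MeOH/CH2Cl2 1:1, 0 °C
Reagents that add atoms: none
Why: Acid-catalysed methanolysis should remove the two primary alkyl silyl ethers much faster than the acid-stable phenolic silyl ether, so the phenol stays masked for the oxidation.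

Step 12
Reactants: 19 diol
Product: 20 5α-hydroxy-11,12-dioxodrim-7-en-1β-yl (E)-3-{4-[(tert-butyldimethylsilyl)oxy]phenyl}prop-2-enoate
Conditions: (COCl)2, DMSO, CH2Cl2, −78 °C; then Et3N, −78 → −40 °C; pH 7 buffer
Reagents that add atoms: none
Why: Swern oxidation activates both primary alcohols before base is added, so the 1,4-diol should go to the 1,4-dialdehyde without lactol or lactone formation, and the cold, brief exposure to amine preserves the epimerisable C9 centre while the tertiary C5–OH is inert.

Step 13
Reactants: 20 silyl-protected dialdehyde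
Product: 21 target, 5α-hydroxy-11,12-dioxodrim-7-en-1β-yl (E)-3-(4-hydroxyphenyl)prop-2-enoate
Conditions: Bu4NF (1.1 equiv), AcOH (1.5 equiv), THF, 0 °C
Reagents that add atoms: none
Why: Fluoride cleavage of the aryl silyl ether, buffered with acetic acid so that the C9 aldehyde centre is not epimerised, should liberate the phenol and give the target.

**Compound list**

1 | 2,6,6-trimethylcyclohex-2-en-1-one | CC1=CCCC(C)(C)C1=O | starting material
2 | (3R)-3-[dimethyl(phenyl)silyl]-2,6,6-trimethylcyclohexan-1-one (C2 epimers) | CC1(C)CC[C@@H]([Si](C)(C)c2ccccc2)C(C)C1=O | intermediate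
3 | (5R)-5-{[(1R,2S,5R)-5-methyl-2-(propan-2-yl)cyclohexyl]oxy}furan-2(5H)-one, (5R)-5-(l-menthyloxy)butenolide | O=C1C=C[C@H](O[C@@H]2C[C@H](C)CC[C@H]2C(C)C)O1 | starting material
4 | (4S,5R)-4-{(1R,6R)-6-[dimethyl(phenyl)silyl]-1,3,3-trimethyl-2-oxocyclohexyl}-5-(l-menthyloxy)oxolan-2-one | CC1(C)CC[C@@H]([Si](C)(C)c2ccccc2)[C@](C)([C@@H]2CC(=O)O[C@H]2O[C@@H]2C[C@H](C)CC[C@H]2C(C)C)C1=O | intermediate
5 | (4S,5R)-4-[(1S,6R)-6-hydroxy-1,3,3-trimethyl-2-oxocyclohexyl]-5-(l-menthyloxy)oxolan-2-one | CC1(C)CC[C@@H](O)[C@](C)([C@@H]2CC(=O)O[C@H]2O[C@@H]2C[C@H](C)CC[C@H]2C(C)C)C1=O | intermediate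
6 | (1R,2S)-2-[(2R,3S)-2-(l-menthyloxy)-5-oxooxolan-3-yl]-2,4,4-trimethyl-3-oxocyclohexyl 2,2-dimethylpropanoate | CC1(C)CC[C@@H](OC(=O)C(C)(C)C)[C@](C)([C@@H]2CC(=O)O[C@H]2O[C@@H]2C[C@H](C)CC[C@H]2C(C)C)C1=O | intermediate
7 | ketene acetal diethyl phosphate of lactone 6 (C8=C12–O–P(O)(OEt)2; other stereocentres as in 6) | CC1(C)CC[C@@H](OC(=O)C(C)(C)C)[C@](C)([C@@H]2C=C(OP(=O)(OCC)OCC)O[C@H]2O[C@@H]2C[C@H](C)CC[C@H]2C(C)C)C1=O | intermediate (not isolated)
8 | (1R,2S)-2-[(2R,3S)-4-(diethoxyphosphoryl)-2-(l-menthyloxy)-5-oxooxolan-3-yl]-2,4,4-trimethyl-3-oxocyclohexyl 2,2-dimethylpropanoate (epimers at the phosphorus-bearing carbon) | CC1(C)CC[C@@H](OC(=O)C(C)(C)C)[C@](C)([C@@H]2C(P(=O)(OCC)OCC)C(=O)O[C@H]2O[C@@H]2C[C@H](C)CC[C@H]2C(C)C)C1=O | intermediate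
9 | acetaldehyde | CC=O | starting material
10 | α-ethylidene lactone: 4-ethylidene analogue of lactone 6 (E/Z mixture; other stereocentres as in 6) | CC1(C)CC[C@@H](OC(=O)C(C)(C)C)[C@](C)([C@@H]2C(=CC)C(=O)O[C@H]2O[C@@H]2C[C@H](C)CC[C@H]2C(C)C)C1=O | intermediate (not isolated)
11 | (11R)-5α-hydroxy-11-(l-menthyloxy)-1β-(pivaloyloxy)drim-7-en-12,11-olide (9α-H, 10β-methyl) | CC1(C)CC[C@@H](OC(=O)C(C)(C)C)[C@]2(C)[C@H]3[C@H](O[C@@H]4C[C@H](C)CC[C@H]4C(C)C)OC(=O)C3=CC[C@@]12O | intermediate
12 | drim-7-ene-1β,5α,11,12-tetraol (9α-H) | CC1(C)CC[C@@H](O)[C@]2(C)[C@@H](CO)C(CO)=CC[C@@]12O | intermediate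
13 | 11,12-bis[(tert-butyldimethylsilyl)oxy]drim-7-ene-1β,5α-diol | CC1(C)CC[C@@H](O)[C@]2(C)[C@@H](CO[Si](C)(C)C(C)(C)C)C(CO[Si](C)(C)C(C)(C)C)=CC[C@@]12O | intermediate
14 | (E)-3-(4-hydroxyphenyl)prop-2-enoic acid (p-coumaric acid) | OC(=O)/C=C/c1ccc(O)cc1 | starting material
15 | tert-butyldimethylsilyl (E)-3-{4-[(tert-butyldimethylsilyl)oxy]phenyl}prop-2-enoate | CC(C)(C)[Si](C)(C)OC(=O)/C=C/c1ccc(O[Si](C)(C)C(C)(C)C)cc1 | intermediate (not isolated)
16 | (E)-3-{4-[(tert-butyldimethylsilyl)oxy]phenyl}prop-2-enoic acid | OC(=O)/C=C/c1ccc(O[Si](C)(C)C(C)(C)C)cc1 | intermediate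
17 | mixed anhydride of 16 with 2,4,6-trichlorobenzoic acid | O=C(/C=C/c1ccc(O[Si](C)(C)C(C)(C)C)cc1)OC(=O)c1c(Cl)cc(Cl)cc1Cl | intermediate (not isolated)
18 | 11,12-bis[(tert-butyldimethylsilyl)oxy]-5α-hydroxydrim-7-en-1β-yl (E)-3-{4-[(tert-butyldimethylsilyl)oxy]phenyl}prop-2-enoate | CC1(C)CC[C@@H](OC(=O)/C=C/c2ccc(O[Si](C)(C)C(C)(C)C)cc2)[C@]2(C)[C@@H](CO[Si](C)(C)C(C)(C)C)C(CO[Si](C)(C)C(C)(C)C)=CC[C@@]12O | intermediate
19 | 5α,11,12-trihydroxydrim-7-en-1β-yl (E)-3-{4-[(tert-butyldimethylsilyl)oxy]phenyl}prop-2-enoate | CC1(C)CC[C@@H](OC(=O)/C=C/c2ccc(O[Si](C)(C)C(C)(C)C)cc2)[C@]2(C)[C@@H](CO)C(CO)=CC[C@@]12O | intermediate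
20 | 5α-hydroxy-11,12-dioxodrim-7-en-1β-yl (E)-3-{4-[(tert-butyldimethylsilyl)oxy]phenyl}prop-2-enoate (9α-H) | CC1(C)CC[C@@H](OC(=O)/C=C/c2ccc(O[Si](C)(C)C(C)(C)C)cc2)[C@]2(C)[C@@H](C=O)C(C=O)=CC[C@@]12O | intermediate
21 | 5α-hydroxy-11,12-dioxodrim-7-en-1β-yl (E)-3-(4-hydroxyphenyl)prop-2-enoate (CNP0323926.1) | CC1(C)CC[C@@H](OC(=O)/C=C/c2ccc(O)cc2)[C@]2(C)[C@@H](C=O)C(C=O)=CC[C@@]12O | target

**Step count and risks**

Total steps: 13. Longest linear sequence: 12 steps (steps 1–8 and 10–13; step 9 is a one-step side branch).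

Steps most likely to fail:

1. Step 6 (the proposed new method). The hindered tertiary aldolate may reopen by retro-vinylogous aldol cleavage, the C9–C10 bond may be lost by retro-Michael scission under base, or facial selectivity at C5 may erode. The fallback generates the dienolate reductively instead of by deprotonation. It sets out from 8: Horner–Wadsworth–Emmons olefination with anhydrous chloroacetaldehyde (NaN(SiMe3)2, THF, −78 → 0 °C) should give the isolated α-(2-chloroethylidene) lactone F1. SmI2 in THF/HMPA at −78 °C should then effect a vinylogous Reformatsky (Barbier-type) closure onto the C5 ketone under non-basic conditions, with the alkoxide captured irreversibly on trivalent samarium. The fallback comes back to the route at 11.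

2. Step 2. Conjugate addition that forms a quaternary carbon next to the silyl-bearing carbon may stall, or proton transfer and reversal may compete. The fallback uses a doubly activated acceptor and sets out from 2 and 3. Bromine addition to 3 and triethylamine-induced dehydrobromination should give (5R)-3-bromo-5-(l-menthyloxy)furan-2(5H)-one F2. Zerovalent-palladium-catalysed P–C coupling with diethyl phosphite (Pd(PPh3)4, Et3N, toluene) should give (5R)-3-(diethoxyphosphoryl)-5-(l-menthyloxy)furan-2(5H)-one F3. The lithium enolate of 2 should add to F3 under the same facial controls to give the silyl phosphonate adduct F4. Fleming–Tamao oxidation should give the hydroxy phosphonate F5, and pivaloylation comes back to the route at 8, so steps 3 to 5 are no longer needed.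

3. Step 10. Acyl transfer to the neopentyl C1–OH, which is also crowded by the C11 silyloxymethyl group, may be too slow with a bulky cinnamoyl donor. The fallback builds the cinnamate on the alcohol instead and sets out from 13. Esterification with the small diethylphosphonoacetic acid (DCC, DMAP, CH2Cl2) should give the 1β-(diethylphosphonoacetate) F6. Horner–Wadsworth–Emmons olefination with commercial 4-[(tert-butyldimethylsilyl)oxy]benzaldehyde (LiCl, DBU, MeCN) should then form the (E)-cinnamate and come back to the route at 18.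

**Further compounds**

F1 | step 6 | 4-(2-chloroethylidene) analogue of lactone 6 (E/Z; other stereocentres as in 6) | CC1(C)CC[C@@H](OC(=O)C(C)(C)C)[C@](C)([C@@H]2C(=CCCl)C(=O)O[C@H]2O[C@@H]2C[C@H](C)CC[C@H]2C(C)C)C1=O
F2 | step 2 | (5R)-3-bromo-5-(l-menthyloxy)furan-2(5H)-one | O=C1C(Br)=C[C@H](O[C@@H]2C[C@H](C)CC[C@H]2C(C)C)O1
F3 | step 2 | (5R)-3-(diethoxyphosphoryl)-5-(l-menthyloxy)furan-2(5H)-one | O=C1C(P(=O)(OCC)OCC)=C[C@H](O[C@@H]2C[C@H](C)CC[C@H]2C(C)C)O1
F4 | step 2 | 3-(diethoxyphosphoryl) derivative of lactone 4 (epimers at the phosphorus-bearing carbon; other stereocentres as in 4) | CC1(C)CC[C@@H]([Si](C)(C)c2ccccc2)[C@](C)([C@@H]2C(P(=O)(OCC)OCC)C(=O)O[C@H]2O[C@@H]2C[C@H](C)CC[C@H]2C(C)C)C1=O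
F5 | step 2 | 3-(diethoxyphosphoryl) derivative of lactone 5 (epimers at the phosphorus-bearing carbon; other stereocentres as in 5) | CC1(C)CC[C@@H](O)[C@](C)([C@@H]2C(P(=O)(OCC)OCC)C(=O)O[C@H]2O[C@@H]2C[C@H](C)CC[C@H]2C(C)C)C1=O
F6 | step 10 | 11,12-bis[(tert-butyldimethylsilyl)oxy]-5α-hydroxydrim-7-en-1β-yl 2-(diethoxyphosphoryl)acetate | CC1(C)CC[C@@H](OC(=O)CP(=O)(OCC)OCC)[C@]2(C)[C@@H](CO[Si](C)(C)C(C)(C)C)C(CO[Si](C)(C)C(C)(C)C)=CC[C@@]12O
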